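Compound numbers used throughout: 1–19 as in the compound list below (5 = diene, 7 = ynoate, 10 = cycloaddition product, 17 = ring A acid, 19 = target).

## The problem

The target 19 is a benzyl ester in which 2-hydroxy-4-methoxy-3,6-dimethylbenzoic acid (ring A) acylates the C6 hydroxymethyl group of a 3,7-dihydroxy-5-methoxyphthalide (benzene ring B fused to lactol ring C). Ring B is hexasubstituted. Going round it, C7a bears the lactone carbonyl, C7 a phenol, C6 the CH2O branch, C5 a methoxy group, C4 the only hydrogen and C3a the lactol carbon. Substitution chemistry on a preformed 5,7-dioxygenated phthalide could not tell C4 from C6. The single stereocentre, C3 (R), is a hemiacylal carbon that equilibrates with the open 2-formylbenzoic acid. No other stereocentre can control it, so it must be set by a reagent, late, and stored in a form that cannot open. The ester linkage is an o-hydroxybenzyl ester with a second ortho donor (5-OMe). Base can expel the carboxylate through an o-quinone methide and strong acid can ionise the benzylic C–O bond, so neither should be used once the linkage exists. The ring A acid is 2,6-disubstituted and chelated, so it is slow to activate at its carbonyl and liable to decarboxylate when heated in acid. The feature that permits a cycloaddition is the pattern of ring B itself: C7–C6–C5–C4 is a 1,3-dioxygenated four-carbon unit with a carbon branch on its second atom, and C7a/C3a are two adjacent carbons at carbonyl oxidation level. This is a 2-substituted 1,3-dioxygenated butadiene plus a 4-oxobut-2-ynoate.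

## Retrosynthesis

**19 from 18.** The last bond cut is the acetyl C–O bond of the (R)-acylal acetate 18. A free lactol cannot be carried through the synthesis, whereas its acetate is configurationally fixed. A methyl pseudo-ester would need aqueous acid or hydroxide for its removal, and both endanger the o-hydroxybenzyl ester. The acetate can be removed by a lipase in a neutral organic medium with retention at C3. The forward step must cleave one ester out of four carbonyl groups; the enzyme's preference for small acyl groups on secondary carbinols provides that selectivity.

**18 from 14 and 17.** The ester is cut at the benzylic CH2–O bond, not at the acyl C–O bond. Acyl activation of the hindered, chelated acid 17 would be slow and would compete with acylation of phenols. With the carbinol 14 as electrophile (Mitsunobu), the carboxylate attacks an unhindered primary carbon. This cut divides the molecule into its two aromatic halves. The forward reaction must leave the acylal and both phenols untouched.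

**17 from 16 from 15.** The acid 17 follows from the commercial ester 15 by methylation of the non-chelated 4-OH (16) and saponification.

**14 from 13 from 12.** Removing the silyl group (14 from 13) and the acetyl group (13 from 12) leads to the racemic lactol 12. The stereocentre is introduced here, on the smallest lactol-bearing intermediate, by lipase-mediated dynamic kinetic acetylation. At this stage the amine needed to racemise the slow enantiomer cannot harm a benzylic ester, because none is present yet. The silyl ether keeps the primary carbinol out of the enzymatic acylation.

**12 from 10.** Ring C is opened at the lactone C1–O2 bond and the lactol carbon is returned to an acetal, giving salicylate 10. The two carbonyl-level carbons are already differentiated as ester and acetal. The forward sequence is acetal hydrolysis followed by saponification assisted by the freed ortho formyl group, which overcomes the hindrance of the chelated ester.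

**10 from 5 and 7 (key disconnection).** Ring B is cut at C3a–C4 and C7–C7a. Diene 5 supplies C7 (with its oxygen), C6 (with the CH2O branch), C5 (with OMe) and C4. Ynoate 7 supplies C7a with the ester and C3a with the acetal. Compared with stepwise functionalisation of a simpler arene, this fixes all six substituents by the choice of partners and needs only regiocontrol, which the polarisation of both partners provides.

**5 from 4 from 3 from 2 from 1.** The diene is the silyl ketene acetal of the β-methoxy enoate 4. Attaching the CH2O branch to the extended enolate of methyl 3-methoxybut-2-enoate was rejected, because 3-alkoxy dienolates tend to react with carbonyl electrophiles at the γ-carbon. Instead the branch is present from the start in methyl 3-hydroxypropanoate (1). After silylation (2), the enolate is C-acetylated to β-keto ester 3, which places the acetyl group unambiguously. O-Methylation then gives 4.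

**7 from 6.** The ynoate comes from commercial 3,3-diethoxyprop-1-yne (6) by carboxylation of its lithium acetylide with methyl chloroformate.

## Roads not taken

**Alternative 1:** Tethered triyne cyclotrimerisation. The cut removes three bonds of ring B at once (C7a–C3a, C6–C7, C4–C5). In the forward sense RhCl(PPh3)3 would cyclotrimerise triyne A1, in which an alkynoate is tied to a propargylic ethoxy acetal carbon through the future lactone oxygen and to a methoxyalkyne through a Si–O–CH2 tether. The product would be tricycle A2, a 3-ethoxyphthalide fused to a benzoxasilole, and oxidation of the aryl–silicon bond would later reveal the C7 phenol and the C6 carbinol.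
- Merits: every substituent position is dictated by the tethers, and rings B and C close in one operation. In bonds formed per step this plan is better than the chosen one, which needs a separate step for ring C.
- Weak points: A1 combines an ynol ether, an acylal-type propargylic ester and a silyl ether tether, all hydrolytically fragile, and its assembly would take more steps than 5 and 7 together. The ester tether must adopt its disfavoured s-cis conformation to close a five-membered lactone. The peroxide-based oxidation of the C–Si bond would meet a base-labile pseudo-ester. A2 is racemic and carries an ethyl pseudo-ester, so the masking and stereochemical problems of the end game remain.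
- Comparison: the chosen plan sets two robust, distillable partners and a well-known cycloaddition against the higher convergence of this cascade.

**Alternative 2:** Ring A built last by acylketene capture and aldol aromatisation. The cuts are the ester C–O bond and the C1–C6 bond of ring A. Heating diketo-dioxinone A3 with the protected ring B alcohol A4 would release an acylketene that the alcohol traps. Cs2CO3 and then acid would cyclise the triketo ester to resorcylate A5.
- Merits: the ester is formed without activating a hindered salicylic acid. On this point the approach is at least as good as a Mitsunobu coupling.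
- Weak points: ring A is the easy half, since its whole skeleton can be bought as 15. A4 is still needed, so the substitution problem of ring B is untouched. A3 takes several steps. Carbonate treatment meets a base-labile pseudo-ester lactone. A5 needs a late selective methylation of its 4-OH. Its methoxymethyl ether and methyl pseudo-ester must then be removed with acid in the presence of the ionisable benzylic ester. The lactol stereocentre is not addressed.
- Comparison: the chosen plan answers the one advantage of this road by making the carboxylate the nucleophile (step 12), and it is shorter.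

**Alternative 3:** Baeyer–Villiger ring expansion of a benzocyclobutenone. The cut removes O2 from between C1 and C3. Peracid (m-CPBA with NaHCO3) would convert the enantioenriched 2-silyloxybenzocyclobutenone A6 into the bis-silyl ether A7 of the target, the oxygenated carbon migrating with retention.
- Merits: the stereocentre is created on a configurationally stable ketone α-carbon and transferred by a stereospecific rearrangement, and the lactol emerges protected. In predictability of stereocontrol this is better than an enzymatic resolution whose sense and rate on this substrate still have to be established.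
- Weak points: A6 is a fully substituted, strained, enantioenriched ring system whose preparation restates the ring B problem and adds an asymmetric α-oxygenation. Migration of the electron-rich aryl carbon can compete with that of the sp3 carbon. The peracid meets two electron-rich arenes. The final fluoride removal of both silyl groups passes through a lactol alkoxide, which invites racemisation, and through a phenoxide ortho to the benzylic ester, which invites o-quinone methide formation.
- Comparison: the chosen plan has a short route to ring B, and it releases the lactol from a stable acylal under neutral enzymatic conditions.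

Key step: step 6

Assumption: the C3 lactol of 19 can racemise through its open formyl acid tautomer, so it is taken that the (R)-lactol is configurationally stable enough to be isolated when released last, in a neutral aprotic medium, and handled without acid or base.

## Route

Step 1
Reactants: 1 methyl 3-hydroxypropanoate
Product: 2 methyl 3-(tert-butyldimethylsilyloxy)propanoate
Conditions: TBSCl, imidazole, CH2Cl2, 0 °C to rt
Reagents that add atoms: tert-butyldimethylsilyl chloride, CC(C)(C)[Si](C)(C)Cl
Why: Imidazole-promoted silylation of a primary alcohol; the silyl ether survives the enolate chemistry and later keeps the primary carbinol out of the lipase acylation.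

Step 2
Reactants: 2 methyl 3-(tert-butyldimethylsilyloxy)propanoate
Product: 3 methyl 2-(tert-butyldimethylsilyloxymethyl)-3-oxobutanoate (racemic)
Conditions: LiN(i-Pr)2, THF, −78 °C; N-methoxy-N-methylacetamide, −78 to −20 °C; aq. NH4Cl
Reagents that add atoms: N-methoxy-N-methylacetamide, CC(=O)N(C)OC
Why: Claisen-type C-acylation of a lithium ester enolate with an N-methoxy-N-methylamide; the chelated tetrahedral adduct persists until work-up, so the β-keto ester is never exposed to enolate and the acetyl group sits unambiguously on the carbon that bears the CH2O branch. At −78 °C β-elimination of silanolate from the enolate is not expected.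

Step 3
Reactants: 3 methyl 2-(tert-butyldimethylsilyloxymethyl)-3-oxobutanoate
Product: 4 methyl 2-(tert-butyldimethylsilyloxymethyl)-3-methoxybut-2-enoate (mixture of double-bond isomers, used as such)
Conditions: NaH, THF/DMPU, 0 °C; Me2SO4, 0 °C to rt
Reagents that add atoms: dimethyl sulfate, COS(=O)(=O)OC
Why: O-Alkylation of a β-keto ester enolate: a dissociated sodium enolate in a dipolar aprotic medium reacts with the hard electrophile dimethyl sulfate on oxygen, and the α-substituent further disfavours C-methylation. Both double-bond isomers give the same diene in step 4.

Step 4
Reactants: 4 methyl 2-(tert-butyldimethylsilyloxymethyl)-3-methoxybut-2-enoate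
Product: 5 2-(tert-butyldimethylsilyloxymethyl)-1,3-dimethoxy-1-(trimethylsilyloxy)buta-1,3-diene
Conditions: LiN(i-Pr)2, THF, −78 °C; Me3SiCl, −78 °C to rt; pentane, filtration under argon
Reagents that add atoms: chlorotrimethylsilane, C[Si](C)(C)Cl
Why: γ-Deprotonation of the β-methoxy enoate gives the extended ester enolate, which is silylated on oxygen (silyl ketene acetal formation, as for the unsubstituted 1,3-dimethoxy-1-silyloxybutadiene). The C4 methyl group is the only position whose anion is conjugated with the ester.

Step 5
Reactants: 6 3,3-diethoxyprop-1-yne
Product: 7 methyl 4,4-diethoxybut-2-ynoate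
Conditions: n-BuLi, THF, −78 °C; ClCO2Me, −78 to 0 °C
Reagents that add atoms: methyl chloroformate, COC(Cl)=O
Why: Acylation of a lithium acetylide with a chloroformate; the acetal is inert to the base.

Step 6
Reactants: 5 2-(tert-butyldimethylsilyloxymethyl)-1,3-dimethoxy-1-(trimethylsilyloxy)buta-1,3-diene; 7 methyl 4,4-diethoxybut-2-ynoate
Product: 10 methyl 6-(diethoxymethyl)-2-hydroxy-4-methoxy-3-(tert-butyldimethylsilyloxymethyl)benzoate, via cyclohexa-1,4-diene cycloadduct 8 (not isolated), via aryl trimethylsilyl ether 9 (not isolated)
Conditions: toluene, 80 °C; then MeOH, SiO2, rt
Reagents that add atoms: none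
Why: A normal-demand Diels–Alder reaction between the electron-rich 1-alkoxy-1-silyloxy diene and the acetylenic ester, the closest known type being the salicylate synthesis from 1,1-dioxygenated 3-oxy dienes and alkynoates. Bond formation is asynchronous: the unsubstituted CH2 terminus of 5 (largest HOMO coefficient) bonds first to the ynoate carbon β to the ester, which carries the acetal, and the ketene acetal carbon then bonds to the α-carbon. The six-membered carbocycle closes by intermolecular (4+2) addition and forms the bonds that become C3a–C4 and C7–C7a. Cycloadduct 8 has a mixed methyl silyl ketal carbon across the ring from the new CH2 group and aromatises by 1,4-elimination of methanol to the silyl ether 9; methanol on silica then frees the phenol, which is stabilised by hydrogen bonding to the ester. No stereocentre survives, since the ketal carbon of 8 becomes aromatic. The only selectivity needed is regiochemical, and it is secured by the matching polarisation of the two partners. The acetal carbon is not a conjugating acceptor, so the ester alone directs. Loss of methanol rather than silanol is expected because the Si–O bond is the stronger one and methoxide is the group that ionises from the ketal.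

Step 7
Reactants: 10 methyl 6-(diethoxymethyl)-2-hydroxy-4-methoxy-3-(tert-butyldimethylsilyloxymethyl)benzoate
Product: 12 rac-3,7-dihydroxy-5-methoxy-6-(tert-butyldimethylsilyloxymethyl)isobenzofuran-1(3H)-one, via formyl ester 11 (not isolated)
Conditions: PPTS, acetone/H2O, rt; then LiOH, THF/H2O, 0 °C; 1 M HCl to pH 3, 0 °C
Reagents that add atoms: water, O; lithium hydroxide, [Li+].[OH-]
Why: Mild hydrolysis of the aryl diethyl acetal, then saponification assisted by the neighbouring formyl group: hydroxide adds to the aldehyde and the resulting alkoxide attacks the hindered, chelated ester intramolecularly. Acidification closes the 2-formylbenzoic acid to its lactol. Any 3-ethoxyphthalide formed in the acid stage is converted to the same carboxylate by LiOH.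

Step 8
Reactants: 12 rac-3,7-dihydroxy-5-methoxy-6-(tert-butyldimethylsilyloxymethyl)isobenzofuran-1(3H)-one
Product: 13 (3R)-3-acetoxy-7-hydroxy-5-methoxy-6-(tert-butyldimethylsilyloxymethyl)isobenzofuran-1(3H)-one
Conditions: Burkholderia cepacia lipase (immobilised), vinyl acetate, Et3N (10 mol %), t-BuOMe, 35 °C
Reagents that add atoms: vinyl acetate, C=COC(C)=O
Why: Lipase-catalysed acylative dynamic kinetic resolution of a cyclic hemiacylal, the reaction type known for 5-hydroxyfuran-2(5H)-ones: the enantiomers of 12 interconvert through the open formyl carboxylate (amine-catalysed) while the enzyme acetylates one of them irreversibly. The (R)-lactol has the spatial arrangement of (R)-indan-1-ol (aryl carbon as large group, ring oxygen as medium group), the enantiomer preferred by this lipase class under the empirical size rule for secondary alcohols, so C3 should be set as R by the enzyme. The phenol and the silyl ether are not substrates.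

Step 9
Reactants: 13 (3R)-3-acetoxy-7-hydroxy-5-methoxy-6-(tert-butyldimethylsilyloxymethyl)isobenzofuran-1(3H)-one
Product: 14 (3R)-3-acetoxy-7-hydroxy-6-(hydroxymethyl)-5-methoxyisobenzofuran-1(3H)-one
Conditions: HF·pyridine, THF, 0 °C to rt
Reagents that add atoms: none
Why: Fluoride cleavage of a primary silyl ether under weakly acidic, non-basic conditions that leave the acylal acetate, the lactone and the C3 configuration untouched.

Step 10
Reactants: 15 methyl 2,4-dihydroxy-3,6-dimethylbenzoate
Product: 16 methyl 2-hydroxy-4-methoxy-3,6-dimethylbenzoate
Conditions: MeI (1.1 equiv), K2CO3, acetone, reflux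
Reagents that add atoms: iodomethane, CI
Why: Williamson methylation selective for the 4-OH, which is more acidic and more nucleophilic than the 2-OH hydrogen-bonded to the ester.

Step 11
Reactants: 16 methyl 2-hydroxy-4-methoxy-3,6-dimethylbenzoate
Product: 17 2-hydroxy-4-methoxy-3,6-dimethylbenzoic acid
Conditions: KOH, DMSO/H2O, 90 °C; then cold 1 M HCl
Reagents that add atoms: potassium hydroxide, [K+].[OH-]
Why: Saponification of a hindered salicylate needs forcing base; the phenoxide carboxylate is stable to it, and cold acidification avoids the decarboxylation to which electron-rich salicylic acids are prone in hot acid.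

Step 12
Reactants: 14 (3R)-3-acetoxy-7-hydroxy-6-(hydroxymethyl)-5-methoxyisobenzofuran-1(3H)-one; 17 2-hydroxy-4-methoxy-3,6-dimethylbenzoic acid
Product: 18 [(3R)-3-acetoxy-7-hydroxy-5-methoxy-1-oxo-1,3-dihydroisobenzofuran-6-yl]methyl 2-hydroxy-4-methoxy-3,6-dimethylbenzoate
Conditions: PPh3, DIAD, THF, 0 °C to rt
Reagents that add atoms: none
Why: Mitsunobu esterification: the primary benzylic carbinol is activated as an oxyphosphonium ion and displaced by the carboxylate of 17, so the hindered acid is never activated at its carbonyl. The phenols are far weaker acids and are hydrogen-bonded, and C3 is not involved.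

Step 13
Reactants: 18 [(3R)-3-acetoxy-7-hydroxy-5-methoxy-1-oxo-1,3-dihydroisobenzofuran-6-yl]methyl 2-hydroxy-4-methoxy-3,6-dimethylbenzoate
Product: 19 [(3R)-3,7-dihydroxy-5-methoxy-1-oxo-1,3-dihydroisobenzofuran-6-yl]methyl 2-hydroxy-4-methoxy-3,6-dimethylbenzoate
Conditions: Burkholderia cepacia lipase (immobilised), n-BuOH, t-BuOMe, 25 °C
Reagents that add atoms: none
Why: Lipase-catalysed alcoholysis, the reverse of step 8, cleaves the acetyl C–O bond, so C3 keeps its configuration, and the enzyme's preference for the (R)-acylal leaves any minor enantiomer behind as acetate. The neutral aprotic medium avoids the o-quinone methide and ionisation pathways of the benzylic ester and limits ring–chain racemisation; the hindered ring A ester is not a lipase substrate.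

## Compound list

1 | methyl 3-hydroxypropanoate | COC(=O)CCO | starting material
2 | methyl 3-(tert-butyldimethylsilyloxy)propanoate | COC(=O)CCO[Si](C)(C)C(C)(C)C | intermediate
3 | methyl 2-(tert-butyldimethylsilyloxymethyl)-3-oxobutanoate (racemic) | COC(=O)C(CO[Si](C)(C)C(C)(C)C)C(C)=O | intermediate
4 | methyl 2-(tert-butyldimethylsilyloxymethyl)-3-methoxybut-2-enoate (mixture of double-bond isomers) | COC(C)=C(CO[Si](C)(C)C(C)(C)C)C(=O)OC | intermediate
5 | 2-(tert-butyldimethylsilyloxymethyl)-1,3-dimethoxy-1-(trimethylsilyloxy)buta-1,3-diene (ketene acetal geometry not defined) | C=C(OC)C(CO[Si](C)(C)C(C)(C)C)=C(OC)O[Si](C)(C)C | intermediate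
6 | 3,3-diethoxyprop-1-yne | C#CC(OCC)OCC | starting material
7 | methyl 4,4-diethoxybut-2-ynoate | CCOC(OCC)C#CC(=O)OC | intermediate
8 | methyl 5-(tert-butyldimethylsilyloxymethyl)-2-(diethoxymethyl)-4,6-dimethoxy-6-(trimethylsilyloxy)cyclohexa-1,4-diene-1-carboxylate (racemic) | COC(=O)C1=C(C(OCC)OCC)CC(OC)=C(CO[Si](C)(C)C(C)(C)C)C1(OC)O[Si](C)(C)C | intermediate (not isolated)
9 | methyl 6-(diethoxymethyl)-4-methoxy-3-(tert-butyldimethylsilyloxymethyl)-2-(trimethylsilyloxy)benzoate | COC(=O)c1c(C(OCC)OCC)cc(OC)c(CO[Si](C)(C)C(C)(C)C)c1O[Si](C)(C)C | intermediate (not isolated)
10 | methyl 6-(diethoxymethyl)-2-hydroxy-4-methoxy-3-(tert-butyldimethylsilyloxymethyl)benzoate | CCOC(OCC)c1cc(OC)c(CO[Si](C)(C)C(C)(C)C)c(O)c1C(=O)OC | intermediate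
11 | methyl 6-formyl-2-hydroxy-4-methoxy-3-(tert-butyldimethylsilyloxymethyl)benzoate | COC(=O)c1c(C=O)cc(OC)c(CO[Si](C)(C)C(C)(C)C)c1O | intermediate (not isolated)
12 | rac-3,7-dihydroxy-5-methoxy-6-(tert-butyldimethylsilyloxymethyl)isobenzofuran-1(3H)-one | COc1cc2c(c(O)c1CO[Si](C)(C)C(C)(C)C)C(=O)OC2O | intermediate
13 | (3R)-3-acetoxy-7-hydroxy-5-methoxy-6-(tert-butyldimethylsilyloxymethyl)isobenzofuran-1(3H)-one | COc1cc2c(c(O)c1CO[Si](C)(C)C(C)(C)C)C(=O)O[C@H]2OC(C)=O | intermediate
14 | (3R)-3-acetoxy-7-hydroxy-6-(hydroxymethyl)-5-methoxyisobenzofuran-1(3H)-one | COc1cc2c(c(O)c1CO)C(=O)O[C@H]2OC(C)=O | intermediate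
15 | methyl 2,4-dihydroxy-3,6-dimethylbenzoate | COC(=O)c1c(C)cc(O)c(C)c1O | starting material
16 | methyl 2-hydroxy-4-methoxy-3,6-dimethylbenzoate | COC(=O)c1c(C)cc(OC)c(C)c1O | intermediate
17 | 2-hydroxy-4-methoxy-3,6-dimethylbenzoic acid | COc1cc(C)c(C(=O)O)c(O)c1C | intermediate
18 | [(3R)-3-acetoxy-7-hydroxy-5-methoxy-1-oxo-1,3-dihydroisobenzofuran-6-yl]methyl 2-hydroxy-4-methoxy-3,6-dimethylbenzoate | COc1cc(C)c(C(=O)OCc2c(OC)cc3c(c2O)C(=O)O[C@H]3OC(C)=O)c(O)c1C | intermediate
19 | [(3R)-3,7-dihydroxy-5-methoxy-1-oxo-1,3-dihydroisobenzofuran-6-yl]methyl 2-hydroxy-4-methoxy-3,6-dimethylbenzoate | COc1cc(C)c(C(=O)OCc2c(OC)cc3c(c2O)C(=O)O[C@H]3O)c(O)c1C | target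

## Step count and risk

Total: 13 steps. Longest linear sequence: 10 steps (steps 1, 2, 3, 4, 6, 7, 8, 9, 12, 13).

**Step 6 (key step).**
- Risk: the cycloaddition of the fully substituted diene with an internal alkyne may be slow enough that thermal oxygen-to-carbon silyl migration or adventitious hydrolysis consumes the ketene acetal. A lesser risk is aromatisation by loss of silanol, which would leave the C7 oxygen methylated.
- Fallback: form the same two bonds ionically. Enoate 4 is deprotonated with LiN(i-Pr)2 at −78 °C and 7 is added. Conjugate addition of the extended enolate through its γ-carbon to the ynoate, Dieckmann-type closure of the resulting allenolate onto the ester of the former enolate, and tautomerisation should give 10 directly. The fallback sets out from 4 and 7 and returns at 10; it creates no new isolated compound (F0).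

**Step 8.**
- Risk: the lipase may acylate this heavily substituted lactol too slowly or with insufficient or opposite enantiopreference. If racemisation of the slow enantiomer lags behind acylation, the process degenerates into a simple kinetic resolution.
- Fallback: non-enzymatic acylative dynamic kinetic resolution of 12 with Ac2O, i-Pr2NEt and a chiral Lewis-base acyl-transfer catalyst (an isothiourea such as benzotetramisole, enantiomer chosen to give the R acylal). This reaction type is documented for 3-hydroxyphthalides, and either product enantiomer is accessible. It sets out from 12 and returns at 13; no new compound (F0).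

**Step 13.**
- Risk: the bulky acylal 18 may be alcoholysed slowly, and 19 may partly racemise by ring–chain tautomerism over a long reaction time.
- Fallback: carry a chloroacetyl group in place of acetyl, removable chemically under near-neutral conditions. From 12, lipase acylation with vinyl chloroacetate gives (3S)-3-(chloroacetoxy)-7-hydroxy-5-methoxy-6-(tert-butyldimethylsilyloxymethyl)isobenzofuran-1(3H)-one F1. Its spatial arrangement is that of 13; the descriptor changes only because chloroacetoxy outranks the ring oxygen. HF·pyridine gives the carbinol (3S)-3-(chloroacetoxy)-7-hydroxy-6-(hydroxymethyl)-5-methoxyisobenzofuran-1(3H)-one F2. Mitsunobu coupling with 17 gives the chloroacetate of the target F3. Thiourea with NaHCO3 in THF/EtOH at rt then removes the chloroacetyl group by S-alkylation and cyclisation, with the C3–O bond intact, and returns to the route at 19.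

**Step 3.**
- Risk: C-methylation, or β-elimination of silanolate from the β-keto ester enolate, which would destroy the CH2O branch.
- Fallback: avoid O-methylation of the keto ester. From 3, Me3SiCl/Et3N gives methyl 2-(tert-butyldimethylsilyloxymethyl)-3-(trimethylsilyloxy)but-2-enoate F4. LiN(i-Pr)2/Me3SiCl gives 2-(tert-butyldimethylsilyloxymethyl)-1-methoxy-1,3-bis(trimethylsilyloxy)buta-1,3-diene F5. Cycloaddition with 7 and methanolysis gives methyl 6-(diethoxymethyl)-2,4-dihydroxy-3-(tert-butyldimethylsilyloxymethyl)benzoate F6. Its non-chelated 4-OH is methylated selectively (MeI, K2CO3, acetone), returning to the route at 10.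

**Step 12.**
- Risk: activation of the o-hydroxybenzyl alcohol may trigger o-quinone methide formation, followed by capture by the reduced azo reagent or by oligomerisation instead of by the carboxylate.
- Fallback: from 14, PPh3/CBr4 gives (3R)-3-acetoxy-6-(bromomethyl)-7-hydroxy-5-methoxyisobenzofuran-1(3H)-one F7. This is alkylated by the carboxylate of 17 (KHCO3, DMF, rt; only the carboxylic acid is deprotonated), returning to the route at 18.

## Further compounds

F0 | step 6 | none | none
F0 | step 8 | none | none
F1 | step 13 | (3S)-3-(chloroacetoxy)-7-hydroxy-5-methoxy-6-(tert-butyldimethylsilyloxymethyl)isobenzofuran-1(3H)-one | COc1cc2c(c(O)c1CO[Si](C)(C)C(C)(C)C)C(=O)O[C@H]2OC(=O)CCl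
F2 | step 13 | (3S)-3-(chloroacetoxy)-7-hydroxy-6-(hydroxymethyl)-5-methoxyisobenzofuran-1(3H)-one | COc1cc2c(c(O)c1CO)C(=O)O[C@H]2OC(=O)CCl
F3 | step 13 | [(3S)-3-(chloroacetoxy)-7-hydroxy-5-methoxy-1-oxo-1,3-dihydroisobenzofuran-6-yl]methyl 2-hydroxy-4-methoxy-3,6-dimethylbenzoate | COc1cc(C)c(C(=O)OCc2c(OC)cc3c(c2O)C(=O)O[C@H]3OC(=O)CCl)c(O)c1C
F4 | step 3 | methyl 2-(tert-butyldimethylsilyloxymethyl)-3-(trimethylsilyloxy)but-2-enoate | COC(=O)C(CO[Si](C)(C)C(C)(C)C)=C(C)O[Si](C)(C)C
F5 | step 3 | 2-(tert-butyldimethylsilyloxymethyl)-1-methoxy-1,3-bis(trimethylsilyloxy)buta-1,3-diene | C=C(O[Si](C)(C)C)C(CO[Si](C)(C)C(C)(C)C)=C(OC)O[Si](C)(C)C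
F6 | step 3 | methyl 6-(diethoxymethyl)-2,4-dihydroxy-3-(tert-butyldimethylsilyloxymethyl)benzoate | CCOC(OCC)c1cc(O)c(CO[Si](C)(C)C(C)(C)C)c(O)c1C(=O)OC
F7 | step 12 | (3R)-3-acetoxy-6-(bromomethyl)-7-hydroxy-5-methoxyisobenzofuran-1(3H)-one | COc1cc2c(c(O)c1CBr)C(=O)O[C@H]2OC(C)=O
A1 | alternative 1 | 1-ethoxyprop-2-yn-1-yl 3-[dimethyl(3-methoxyprop-2-yn-1-yloxy)silyl]prop-2-ynoate (racemic triyne) | C#CC(OCC)OC(=O)C#C[Si](C)(C)OCC#COC
A2 | alternative 1 | tricyclic 3-ethoxy-5-methoxyphthalide fused at C6/C7 to a 1,1-dimethylbenzoxasilole (racemic) | CCOC1OC(=O)c2c1cc(OC)c1CO[Si](C)(C)c21
A3 | alternative 2 | 2,2-dimethyl-6-(3,5-dioxohexan-2-yl)-4H-1,3-dioxin-4-one | CC(=O)CC(=O)C(C)C1=CC(=O)OC(C)(C)O1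
A4 | alternative 2 | 6-(hydroxymethyl)-3,5-dimethoxy-7-(methoxymethoxy)isobenzofuran-1(3H)-one (racemic) | COCOc1c(CO)c(OC)cc2C(OC)OC(=O)c12
A5 | alternative 2 | [3,5-dimethoxy-7-(methoxymethoxy)-1-oxo-1,3-dihydroisobenzofuran-6-yl]methyl 2,4-dihydroxy-3,6-dimethylbenzoate (racemic) | COCOc1c(COC(=O)c3c(C)cc(O)c(C)c3O)c(OC)cc2C(OC)OC(=O)c12
A6 | alternative 3 | enantioenriched 2-(tert-butyldimethylsilyloxy)benzocyclobutenone carrying the ring B substituents and the ring A ester | COc1cc2c(c(O[Si](C)(C)C(C)(C)C)c1COC(=O)c1c(C)cc(OC)c(C)c1O)C(=O)[C@H]2O[Si](C)(C)C(C)(C)C
A7 | alternative 3 | bis(tert-butyldimethylsilyl) ether of the target (lactol and C7 phenol silylated) | COc1cc2c(c(O[Si](C)(C)C(C)(C)C)c1COC(=O)c1c(C)cc(OC)c(C)c1O)C(=O)O[C@H]2O[Si](C)(C)C(C)(C)C
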